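## Analysis of the target

Compound 34 is an ester of two cadinane-type halves: the alcohol half is a cyclohexane (ring A) cis-fused to a seven-membered unsaturated lactone (ring B) whose alkene carries a free carboxylic acid, and the acyl half is a cyclohexene (ring C) joined through its allylic ring carbon to a 2-(hydroxymethyl)propenoate. Ring A has four contiguous stereocentres, namely the isopropyl carbon, the two fusion carbons and a tertiary carbinol that also bears the esterified CH2O arm; the isopropyl group is trans to the neighbouring ring B carbon, the two ring B bonds are cis, and the tertiary hydroxyl is cis (its CH2O arm trans) to the lactone carbonyl carbon. Ring C has two stereocentres, with the isopropyl group trans to the side chain. In both rings the isopropyl carbon is (S) with the neighbouring carbon substituent trans, so both halves map onto one enone, 4. The ring B lactone is an allylic ester of the 2-(acyloxymethyl)acrylate kind, so it is ionised by zerovalent palladium and attacked in SN2′ fashion by amines and phosphines, and its α-carbon carries an axial carboxyl carbon beside a β-hydroxyl, so base can epimerise it or trigger retro-aldol cleavage. The hard points are the contra-thermodynamic all-cis array (oxygen, carboxyl carbon, ring B carbon) on ring A, and the union, in which a neopentyl-type primary alcohol must be acylated by an acid that carries its own free primary hydroxyl. The strategy rests on C-2 of the propenoate, the alkene carbon not bonded to ring C, which bears both the carboxyl carbon and the hydroxymethyl carbon with the carboxyl trans to ring C. The atoms O–CH2–C(2)–C(=O) are therefore the four ring atoms of an α-alkylidene β-lactone in opened form.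

## Retrosynthetic reasoning

**34 to 33.** The last operation only removes a primary silyl ether (ring C) and a tert-butyl ester (ring B acid), both by acid. The target tolerates acid far better than base, so 33 carries only acid-labile groups.

**33 to 32, then 30 + 31 (ring B).** The trisubstituted ring B alkene is cut by ring-closing metathesis, and the allylic C–O bond of the lactone by carboxylate alkylation with 31. Closing ring B last means the lactone carbonyl never sits next to a free primary alkoxide. With ring B in place, that alkoxide could attack the lactone carbonyl on the adjacent ring carbon and contract the ring to a γ-lactone. The metathesis has to join a vinyl group and a 1,1-disubstituted acrylate held cis on ring A.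

**30 to 29 + 17 (the union).** The ester C–O bond between the halves is cut so that the acyl partner is the β-lactone 17. In 17 the acid is activated by ring strain and its hydroxymethyl is tied up in the same ring, so no coupling reagent and no protecting group are needed. The nucleophile is the primary alkoxide of 29, whose carboxyl group is a carboxylate during the union. A carboxylate cannot be attacked by the neighbouring alkoxide and makes the adjacent ring carbon non-enolisable.

**17 to 16 (key disconnection).** Two bonds are cut: from the alkene carbon to the lactone carbonyl carbon, and from that carbonyl carbon to the ring oxygen. Forward, a one-carbon carbonyl unit is inserted into the vinyl iodide by palladium and captured by the neighbouring hydroxymethyl. The alkene geometry of 16 (iodine trans to ring C) becomes that of 17 unchanged.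

**16 to 15 to 14.** Iodine is traded for tin, and the vinylstannane comes from the propargylic alcohol 14 by syn-hydrostannation. The syn addition fixes the geometry, and the hydroxyl together with the branched ring carbon steers tin to the carbinol-side alkyne carbon.

**14 back to 9.** The ring C hydroxymethyl carbon is disconnected at its bond to the ring alkene. Forward: enol triflate 10 from silyl enol ether 9, methoxycarbonylation to 11, reduction to 12, silylation to 13, release of the propargylic hydroxyl to 14. The two hydroxyls are told apart because one arrives as the PMB ether of 6.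

**9 to 4 + 6, and 6 to 5.** The bond between ring C and the alkyne is cut as a conjugate addition to 4. Attack anti to the isopropyl group gives the trans pair, and trapping on oxygen fixes the position of the future ring alkene.

**29 back to 19 (alcohol half).** The carboxyl carbon and the vinyl carbon on neighbouring ring carbons of 29 are seen as the two former sp3 carbons of a cis-fused cyclobutane. Forward: hydroxymethyl addition to the ketone of 19 (via 21 from 20) and Tamao oxidation give 23, protected as 24. Ozonolysis gives cyclobutanone 25. Its silyl enol ether 26 is cleaved to aldehyde acid 27, methylenation gives 28, and acetonide removal gives 29. The four-membered ring guarantees the cis relation that a cyclohexanone enolate would not give. Its α-carbon, axial on ring A, directs the nucleophile to the opposite face of the ketone.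

**19 to 4 + 18.** The cyclobutane is cut into the enone 4 and allene 18 ([2+2] photocycloaddition anti to isopropyl). The same enone therefore serves both halves.

**4 to 3 to 1 + 2.** The enone is opened by retro-aldol condensation to keto aldehyde 3, which is cut at the bond made by an enamine-catalysed Michael addition of 1 to 2.

## Alternatives that were turned down

**Alternative 1:** Ring C is assembled from three components instead of from 4. The disconnection cuts the bond between its two stereocentres, the bond between its two methylene carbons, and the ring double bond.

- **Forward key step.** A diarylprolinol silyl ether converts the protected hydroxy aldehyde A2 into an enamine that adds to the branched nitroalkene A3. The resulting nitronate adds to acrolein A4, and aldol condensation closes the nitrocyclohexenecarbaldehyde A1.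
- **For.** Three C–C bonds and both ring stereocentres (trans) form in one flask under catalyst control. On ring construction alone it is stronger than the chosen route, which spends six steps (4 to 9) on ring C after the enone.
- **Against.** The nitro group is only a relay and must be removed from a secondary carbon by a sluggish tin-hydride chain. The isopropyl-branched nitroalkene A3 is a slow acceptor, and the aldehyde A2 and acrolein A4 can also condense with each other outside the intended sequence. A1 still lacks the whole propenoate: an olefination must set the trisubstituted geometry, and the resulting hydroxy acid needs protection and activation for the union.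
- **Comparison.** The chosen strategy offers one enone for both halves, an alkyne holding exactly the three side-chain carbons with geometry from a syn addition, and a key step that creates the carboxyl group already activated.

**Alternative 2:** Rings A and B are made together. The disconnection cuts the bond between the two fusion carbons and the bond from the carbon next to the fusion to the future carboxyl-bearing carbon.

- **Forward key step.** Irradiation of the tetronic acid A5 adds its enol double bond across the tethered vinyl group, and retro-aldol opening of the cyclobutanol expands the furanone to the bicyclic keto lactone A6.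
- **For.** Ring A, ring B with its lactone, and the cis fusion arise in one operation. In bond economy for the alcohol half it is stronger than the sequence used here (intermolecular photocycloaddition, two ozonolyses, metathesis).
- **Against.** A5 must carry the isopropyl centre and the quaternary acetonide carbon, both set on an open chain. The two new fusion centres depend on how a flexible tether folds. The ketone of A6 lies between an O–CH2 and a C–CH2 group, so the enol triflate needed for the unsaturated acid faces a regiochemical choice. The acyl half and the union are untouched.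
- **Comparison.** The chosen route takes ring A and its isopropyl centre from the same enone as ring C, so the photochemical step meets only one stereocentre, directly beside the reacting alkene. Its risk is concentrated in forming the acyl donor.

**Alternative 3:** Ring A is closed by the bond between the acid α-carbon and the carbinol carbon.

- **Forward key step.** Activation of the keto acid A7 with a 2-halopyridinium salt and 4-pyrrolidinopyridine gives an ammonium enolate that adds to the ketone, and the alkoxide closes the fused β-lactone A8.
- **For.** The four-membered ring forces the tertiary oxygen and the carboxyl carbon cis. The chosen route must earn that relation through face-selective addition to a ketone, so on this point the alternative is stronger. Its β-lactone is also an activated acyl group for building the ring B ester.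
- **Against.** The two new centres must be related to the two existing ones from an open chain. The carboxyl carbon has to end up axial and cis to the acetal-bearing neighbour, against the preference of a chair-like aldol transition state. The ketone is a hindered α-silyloxy ketone. A7 needs two adjacent stereocentres made acyclically. The β-lactone of a tertiary alcohol can lose CO2. The acyl half remains unsolved.
- **Comparison.** Both plans use a β-lactone. Here it sits in the half whose target substructure is exactly the ring-opened lactone, so opening it is the union. In A8 it would have to be opened and replaced by a seven-membered lactone.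

Key step: step 12

Remark: the (S)-diarylprolinol ether in step 1 is assumed to direct attack to the enamine face remote from its diarylmethyl group, as it does with other Michael acceptors, which gives (S)-3.

## Route

Step 1
Reactants: 1 3-methylbutanal (isovaleraldehyde); 2 but-3-en-2-one (methyl vinyl ketone)
Product: 3 (S)-2-isopropyl-5-oxohexanal
Conditions: (S)-2-(methoxydiphenylmethyl)pyrrolidine (5 mol %), ethyl 3,4-dihydroxybenzoate (20 mol %), neat, 4 °C
Reagents that add atoms: none
Why: Enamine-catalysed Michael addition of an aldehyde to an enone; the enone approaches the enamine face remote from the diarylmethyl group, which should set the isopropyl-bearing carbon as (S), and the catechol activates the enone by hydrogen bonding.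

Step 2
Reactants: 3 (S)-2-isopropyl-5-oxohexanal
Product: 4 (S)-4-isopropylcyclohex-2-en-1-one [(S)-cryptone]
Conditions: LiOH (0.2 equiv), i-PrOH, rt
Reagents that add atoms: none
Why: Intramolecular aldol condensation of the methyl ketone onto the aldehyde followed by dehydration; the mild hydroxide should close the ring faster than the α-branched aldehyde epimerises.

Step 3
Reactants: 5 prop-2-yn-1-ol (propargyl alcohol)
Product: 6 1-methoxy-4-[(prop-2-yn-1-yloxy)methyl]benzene
Conditions: NaH, 4-methoxybenzyl chloride, Bu4NI (cat.), THF, 0 °C to rt
Reagents that add atoms: 4-methoxybenzyl chloride, COc1ccc(CCl)cc1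
Why: Williamson ether synthesis; the PMB group keeps the propargylic oxygen distinct from the ring hydroxymethyl made later and is removed oxidatively.

Step 4
Reactants: 6 1-methoxy-4-[(prop-2-yn-1-yloxy)methyl]benzene; 4 (S)-cryptone
Product: 9 tert-butyl({(3S,4S)-4-isopropyl-3-[3-(4-methoxybenzyloxy)prop-1-yn-1-yl]cyclohex-1-en-1-yl}oxy)dimethylsilane (3,4-trans), via lithium acetylide 7 (not isolated), via dimethylalkynylalane 8 (not isolated)
Conditions: n-BuLi, Et2O, −78 °C; Me2AlCl, −78 to 0 °C; then 4 and TBSOTf, −78 to −40 °C; Et3N, aq. NaHCO3
Reagents that add atoms: tert-butyldimethylsilyl triflate, CC(C)(C)[Si](C)(C)OS(=O)(=O)C(F)(F)F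
Why: Silyl-triflate-promoted conjugate addition of an alkynylalane; a ring enone cannot reach the s-cis geometry that an unassisted alkynylalane needs, so the triflate activates the carbonyl and the enolate is caught on oxygen. The alkynyl group enters anti to the isopropyl group (3,4-trans) and the enol ether double bond lies toward the new substituent.

Step 5
Reactants: 9 silyl enol ether
Product: 10 (3S,4S)-4-isopropyl-3-[3-(4-methoxybenzyloxy)prop-1-yn-1-yl]cyclohex-1-en-1-yl trifluoromethanesulfonate
Conditions: CsF, PhNTf2, DME, rt
Reagents that add atoms: N-phenylbis(trifluoromethanesulfonimide), O=S(=O)(N(c1ccccc1)S(=O)(=O)C(F)(F)F)C(F)(F)F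
Why: Fluoride releases the regiodefined enolate, which is sulfonylated on oxygen before it can equilibrate, so the triflate keeps the double-bond position fixed in step 4.

Step 6
Reactants: 10 enol triflate
Product: 11 methyl (3S,4S)-4-isopropyl-3-[3-(4-methoxybenzyloxy)prop-1-yn-1-yl]cyclohex-1-ene-1-carboxylate
Conditions: Pd(OAc)2 (5 mol %), PPh3 (10 mol %), CO (1 atm), MeOH, Et3N, DMF, 50 °C
Reagents that add atoms: carbon monoxide, [C-]#[O+]; methanol, CO
Why: Palladium-catalysed alkoxycarbonylation of a vinyl triflate; oxidative addition, CO insertion and methanolysis install the ring C one-carbon unit, and the vinylpalladium cannot reach the alkyne two atoms away.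

Step 7
Reactants: 11 methyl ester
Product: 12 {(3S,4S)-4-isopropyl-3-[3-(4-methoxybenzyloxy)prop-1-yn-1-yl]cyclohex-1-en-1-yl}methanol
Conditions: i-Bu2AlH (2.5 equiv), CH2Cl2, −78 °C; Rochelle salt
Reagents that add atoms: none
Why: 1,2-Reduction of a conjugated ester to the allylic alcohol by an aluminium hydride; the alkyne and the PMB ether are inert.

Step 8
Reactants: 12 allylic alcohol
Product: 13 tert-butyl({(3S,4S)-4-isopropyl-3-[3-(4-methoxybenzyloxy)prop-1-yn-1-yl]cyclohex-1-en-1-yl}methoxy)dimethylsilane
Conditions: TBSCl, imidazole, CH2Cl2, rt
Reagents that add atoms: tert-butyldimethylsilyl chloride, CC(C)(C)[Si](C)(C)Cl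
Why: Silylation of a primary alcohol; the ring hydroxymethyl must stay masked so that only one hydroxyl can capture the acylpalladium in step 12 and only one alkoxide exists in step 21.

Step 9
Reactants: 13 silyl ether
Product: 14 3-[(1S,6S)-3-{[tert-butyl(dimethyl)silyloxy]methyl}-6-isopropylcyclohex-2-en-1-yl]prop-2-yn-1-ol
Conditions: DDQ, CH2Cl2/pH 7 buffer (10:1), 0 °C
Reagents that add atoms: none
Why: Oxidative cleavage of a PMB ether by hydride abstraction from the electron-rich benzylic position; the silyl ether and the alkyne are untouched.

Step 10
Reactants: 14 propargylic alcohol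
Product: 15 2-(tributylstannyl)-3-[3-{[tert-butyl(dimethyl)silyloxy]methyl}-6-isopropylcyclohex-2-en-1-yl]prop-2-en-1-ol (tin trans to ring C; ring 1,6-trans; isopropyl carbon S)
Conditions: Bu3SnH (1.3 equiv, slow addition), PdCl2(PPh3)2 (2 mol %), THF, 0 °C
Reagents that add atoms: tributyltin hydride, CCCC[SnH](CCCC)CCCC
Why: Palladium-catalysed syn-hydrostannation of a propargylic alcohol; hydrogen and tin add to the same side, and tin goes to the carbinol-side carbon because of the oxygen substituent and because the other alkyne carbon bears the branched ring carbon.

Step 11
Reactants: 15 vinylstannane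
Product: 16 2-iodo-3-[3-{[tert-butyl(dimethyl)silyloxy]methyl}-6-isopropylcyclohex-2-en-1-yl]prop-2-en-1-ol (iodine trans to ring C and cis to the vinylic hydrogen)
Conditions: I2 (1.05 equiv), CH2Cl2, 0 °C; aq. Na2S2O3
Reagents that add atoms: iodine, II
Why: Iododestannylation of a vinylstannane proceeds with retention at the sp2 carbon, so the geometry set in step 10 is carried into the iodide.

Step 12
Reactants: 16 2-iodoallylic alcohol
Product: 17 3-{[3-{[tert-butyl(dimethyl)silyloxy]methyl}-6-isopropylcyclohex-2-en-1-yl]methylidene}oxetan-2-one (lactone carbonyl trans to ring C)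
Conditions: Pd(PPh3)4 (5 mol %), CO (3 atm), K2CO3 (2 equiv), THF, 40 °C
Reagents that add atoms: carbon monoxide, [C-]#[O+]
Why: Zerovalent palladium adds oxidatively to the C–I bond of 16 with retention of alkene geometry, CO inserts to give an acylpalladium iodide, and the hydroxymethyl on the same alkene carbon, deprotonated with the help of carbonate, closes an acyl(alkoxo)palladacycle from which C–O reductive elimination releases the lactone and the catalyst. The closest known reaction type is the palladium-catalysed cyclocarbonylation of 2-halo allylic alcohols to α-methylene and α-alkylidene β-lactones. The one new ring is closed in a 4-exo-trig sense, the hydroxyl oxygen attacking the acyl carbon. No stereocentre is formed; the geometry of 17 is that of 16, so the new carbonyl carbon ends up trans to ring C. The step needs intramolecular capture to beat intermolecular alcoholysis and hydrodeiodination, and this is secured because the only free hydroxyl sits beside the acylated carbon (the ring hydroxymethyl is silylated) and CO pressure keeps insertion ahead of reduction. The insoluble carbonate is too weak to shift the doubly allylic hydrogen on ring C or to open the product.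

Step 13
Reactants: 4 (S)-cryptone; 18 propa-1,2-diene (allene)
Product: 19 5-isopropyl-8-methylidenebicyclo[4.2.0]octan-2-one (cis-fused; four-membered ring anti to isopropyl; isopropyl carbon S)
Conditions: hν (medium-pressure Hg lamp, Pyrex filter), excess 18, THF, −78 °C; then filtration through neutral alumina
Reagents that add atoms: none
Why: Enone–allene [2+2] photocycloaddition; the central allene carbon bonds to the α-carbon (head-to-head), the small ring forces a cis fusion, and approach anti to the isopropyl group on the adjacent carbon sets both new stereocentres. Alumina converts any trans-fused adduct into the cis isomer.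

Step 14
Reactants: 19 photoadduct; 20 (chloromethyl)(isopropoxy)dimethylsilane
Product: 22 5-isopropyl-2-{[isopropoxy(dimethyl)silyl]methyl}-8-methylidenebicyclo[4.2.0]octan-2-ol (hydroxyl on the face of the four-membered ring), via silylmethyl Grignard reagent 21 (not isolated)
Conditions: 20, Mg, THF, rt; then 19, THF, 0 °C; aq. NH4Cl
Reagents that add atoms: none
Why: Grignard addition of a hydroxymethyl anion equivalent to a ketone; the cyclobutane carbon on the α-position is axial on the six-membered ring and blocks its own face, so the carbon nucleophile enters anti to it and the hydroxyl ends up cis to the four-membered ring.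

Step 15
Reactants: 22 β-hydroxysilane
Product: 23 2-(hydroxymethyl)-5-isopropyl-8-methylidenebicyclo[4.2.0]octan-2-ol
Conditions: 30% H2O2, KF, KHCO3, THF/MeOH (1:1), rt
Reagents that add atoms: hydrogen peroxide, OO
Why: Tamao oxidation of the alkoxysilane converts the C–Si bond into C–OH with retention; the buffered fluoride conditions avoid Peterson elimination and leave the alkene alone.

Step 16
Reactants: 23 diol
Product: 24 5-isopropyl-2',2'-dimethyl-8-methylidenespiro[bicyclo[4.2.0]octane-2,4'-[1,3]dioxolane]
Conditions: 2,2-dimethoxypropane, PPTS (cat.), CH2Cl2, rt
Reagents that add atoms: 2,2-dimethoxypropane, COC(C)(C)OC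
Why: Acetonide formation from a 1,2-diol; the tertiary oxygen must be capped because a free β-hydroxyl would trigger retro-aldol opening of the cyclobutanone made next.

Step 17
Reactants: 24 acetonide
Product: 25 5-isopropyl-2',2'-dimethylspiro[bicyclo[4.2.0]octane-2,4'-[1,3]dioxolan]-8-one
Conditions: O3, CH2Cl2, −78 °C; PPh3, −78 °C to rt
Reagents that add atoms: ozone, [O-][O+]=O
Why: Ozonolysis of the only alkene (the exocyclic methylene) with reductive work-up gives the cyclobutanone under neutral conditions.

Step 18
Reactants: 25 cyclobutanone
Product: 27 7-formyl-8-isopropyl-2,2-dimethyl-1,3-dioxaspiro[4.5]decane-6-carboxylic acid (carboxyl and formyl cis and on the face of O-1; isopropyl trans to formyl), via trimethylsilyl enol ether 26 (not isolated)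
Conditions: LDA, Me3SiCl (internal quench), THF, −78 °C; then O3, CH2Cl2/MeOH, −78 °C; Me2S; work-up at pH 4
Reagents that add atoms: ozone, [O-][O+]=O
Why: Kinetic enolisation removes a hydrogen from the unhindered ring CH2 and not from the methine beside the spiro centre, and ozonolysis of the silyl enol ether cleaves the four-membered ring into a carboxylic acid (former carbonyl carbon) and an aldehyde. The cis relation of the two carbons is inherited from the cyclobutane.

Step 19
Reactants: 27 aldehyde acid
Product: 28 7-ethenyl-8-isopropyl-2,2-dimethyl-1,3-dioxaspiro[4.5]decane-6-carboxylic acid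
Conditions: Ph3PCH3Br (3.5 equiv), KHMDS (3.3 equiv), THF, 0 °C to rt; work-up at pH 4
Reagents that add atoms: methyltriphenylphosphonium bromide, C[P+](c1ccccc1)(c1ccccc1)c1ccccc1.[Br-]
Why: Wittig methylenation; excess ylide first forms the carboxylate, which protects the adjacent methine from deprotonation, and the formyl-bearing carbon already has its more stable equatorial arrangement trans to isopropyl.

Step 20
Reactants: 28 vinyl acid
Product: 29 2-ethenyl-6-hydroxy-6-(hydroxymethyl)-3-isopropylcyclohexane-1-carboxylic acid (1,2-cis; 2,3-trans; tertiary hydroxyl cis to carboxyl; isopropyl carbon S)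
Conditions: AcOH/H2O (4:1), 35 °C
Reagents that add atoms: none
Why: Acid hydrolysis of the acetonide; the hydroxymethyl and carboxyl groups are trans-diaxial on the preferred chair, so γ-lactonisation is slow in the aqueous medium, and any lactone formed would be reopened on forming the dianion.

Step 21
Reactants: 29 diol acid; 17 α-alkylidene β-lactone
Product: 30 2-ethenyl-6-hydroxy-3-isopropyl-6-({[2-(hydroxymethyl)-3-(3-{[tert-butyl(dimethyl)silyloxy]methyl}-6-isopropylcyclohex-2-en-1-yl)prop-2-enoyl]oxy}methyl)cyclohexane-1-carboxylic acid (ring A configuration as in 29; ring C configuration and alkene geometry as in 17)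
Conditions: NaHMDS (2.05 equiv), THF, −78 °C; then 17 (1.1 equiv), −78 to −40 °C; AcOH quench
Reagents that add atoms: none
Why: Acyl–oxygen cleavage of a β-lactone by a hard alkoxide, driven by ring strain, transfers the whole acyl half and releases its hydroxymethyl group. The carboxylate of 29 is a spectator that prevents enolisation or retro-aldol cleavage next to it and offers the alkoxide no neighbouring ester carbonyl; the tertiary alkoxide is too hindered to compete.

Step 22
Reactants: 30 acid; 31 tert-butyl 2-(bromomethyl)prop-2-enoate
Product: 32 2-(tert-butoxycarbonyl)prop-2-en-1-yl ester of 30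
Conditions: Cs2CO3 (1.0 equiv), DMF, 0 °C to rt
Reagents that add atoms: none
Why: O-alkylation of a caesium carboxylate by an activated allylic bromide (direct or SN2′ displacement gives the same ester); this avoids activating a hindered axial acid, and carbonate does not alkylate the free hydroxyls.

Step 23
Reactants: 32 diene
Product: 33 tert-butyl ester and ring C silyl ether of 34
Conditions: second-generation Hoveyda–Grubbs catalyst (H2IMes)Cl2Ru=CH(C6H4-2-O-i-Pr) (10 mol %), toluene (2 mM), 80 °C
Reagents that add atoms: none
Why: Ring-closing metathesis between the vinyl group and the 1,1-disubstituted acrylate, held cis on ring A; the ring allows only one alkene geometry, and the trisubstituted alkenes of the acyl half and ring C are too hindered to engage the ruthenium carbene.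

Step 24
Reactants: 33 protected target
Product: 34 9-hydroxy-9-({[2-(hydroxymethyl)-3-(3-(hydroxymethyl)-6-isopropylcyclohex-2-en-1-yl)prop-2-enoyl]oxy}methyl)-6-isopropyl-1-oxo-1,3,5a,6,7,8,9,9a-octahydro-2-benzoxepine-4-carboxylic acid (target; ring A: cis fusion, isopropyl trans to the ring B carbon, tertiary hydroxyl cis to the lactone carbonyl carbon; ring C 1,6-trans; propenoate carboxyl trans to ring C)
Conditions: CF3CO2H/CH2Cl2/H2O (20:75:5), 0 °C to rt; evaporation with toluene
Reagents that add atoms: none
Why: Acidolysis cleaves the tert-butyl ester by alkyl–oxygen fission and the primary silyl ether by solvolysis; the tertiary alcohol, flanked by an acyloxymethyl group and a carbonyl-bearing carbon, is slow to ionise, and no base touches the epimerisable lactone.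

## Compound list

1 | 3-methylbutanal (isovaleraldehyde) | CC(C)CC=O | starting material
2 | but-3-en-2-one (methyl vinyl ketone) | CC(=O)C=C | starting material
3 | (S)-2-isopropyl-5-oxohexanal | CC(C)[C@H](CCC(C)=O)C=O | intermediate
4 | (S)-4-isopropylcyclohex-2-en-1-one, (S)-cryptone | CC(C)[C@@H]1CCC(=O)C=C1 | intermediate
5 | prop-2-yn-1-ol (propargyl alcohol) | C#CCO | starting material
6 | 1-methoxy-4-[(prop-2-yn-1-yloxy)methyl]benzene | COc1ccc(COCC#C)cc1 | intermediate
7 | lithium 3-(4-methoxybenzyloxy)prop-1-yn-1-ide | COc1ccc(COCC#C[Li])cc1 | intermediate (not isolated)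
8 | dimethyl[3-(4-methoxybenzyloxy)prop-1-yn-1-yl]alane | COc1ccc(COCC#C[Al](C)C)cc1 | intermediate (not isolated)
9 | tert-butyldimethylsilyl enol ether of the trans conjugate adduct | COc1ccc(COCC#C[C@@H]2C=C(O[Si](C)(C)C(C)(C)C)CC[C@H]2C(C)C)cc1 | intermediate
10 | ring C enol triflate | COc1ccc(COCC#C[C@@H]2C=C(OS(=O)(=O)C(F)(F)F)CC[C@H]2C(C)C)cc1 | intermediate
11 | ring C methyl ester | COc1ccc(COCC#C[C@@H]2C=C(C(=O)OC)CC[C@H]2C(C)C)cc1 | intermediate
12 | ring C allylic alcohol | COc1ccc(COCC#C[C@@H]2C=C(CO)CC[C@H]2C(C)C)cc1 | intermediate
13 | ring C silyl ether, PMB propargyl ether | COc1ccc(COCC#C[C@@H]2C=C(CO[Si](C)(C)C(C)(C)C)CC[C@H]2C(C)C)cc1 | intermediate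
14 | ring C propargylic alcohol | OCC#C[C@@H]1C=C(CO[Si](C)(C)C(C)(C)C)CC[C@H]1C(C)C | intermediate
15 | ring C 2-stannyl allylic alcohol | CCCC[Sn](CCCC)(CCCC)/C(CO)=C/[C@@H]1C=C(CO[Si](C)(C)C(C)(C)C)CC[C@H]1C(C)C | intermediate
16 | ring C 2-iodoallylic alcohol | I/C(=C/[C@@H]1C=C(CO[Si](C)(C)C(C)(C)C)CC[C@H]1C(C)C)CO | intermediate
17 | α-alkylidene β-lactone of the acid fragment | O=C1OC/C1=C\[C@@H]2C=C(CO[Si](C)(C)C(C)(C)C)CC[C@H]2C(C)C | intermediate
18 | propa-1,2-diene (allene) | C=C=C | starting material
19 | 5-isopropyl-8-methylidenebicyclo[4.2.0]octan-2-one | CC(C)[C@@H]1CCC(=O)[C@H]2C(=C)C[C@@H]12 | intermediate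
20 | (chloromethyl)(isopropoxy)dimethylsilane | CC(C)O[Si](C)(C)CCl | starting material
21 | [isopropoxy(dimethyl)silyl]methylmagnesium chloride | CC(C)O[Si](C)(C)C[Mg]Cl | intermediate (not isolated)
22 | β-hydroxysilane adduct | CC(C)[C@@H]1CC[C@](O)(C[Si](C)(C)OC(C)C)[C@H]2C(=C)C[C@@H]12 | intermediate
23 | bicyclic 1,2-diol | CC(C)[C@@H]1CC[C@](O)(CO)[C@H]2C(=C)C[C@@H]12 | intermediate
24 | spiro acetonide of 23 | CC(C)[C@@H]1CC[C@]5(COC(C)(C)O5)[C@H]2C(=C)C[C@@H]12 | intermediate
25 | spiro acetonide cyclobutanone | CC(C)[C@@H]1CC[C@]5(COC(C)(C)O5)[C@H]2C(=O)C[C@@H]12 | intermediate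
26 | trimethylsilyl enol ether of 25 | CC(C)[C@@H]1CC[C@]5(COC(C)(C)O5)[C@H]2C(O[Si](C)(C)C)=C[C@@H]12 | intermediate (not isolated)
27 | aldehyde acid (acetonide) | CC(C)[C@@H]1CC[C@]5(COC(C)(C)O5)[C@@H](C(=O)O)[C@H]1C=O | intermediate
28 | vinyl acid (acetonide) | CC(C)[C@@H]1CC[C@]5(COC(C)(C)O5)[C@@H](C(=O)O)[C@H]1C=C | intermediate
29 | diol acid (alcohol fragment) | CC(C)[C@@H]1CC[C@](O)(CO)[C@@H](C(=O)O)[C@H]1C=C | intermediate
30 | coupled hydroxy ester acid | CC(C)[C@@H]1CC[C@](O)(COC(=O)/C(=C/[C@@H]2C=C(CO[Si](C)(C)C(C)(C)C)CC[C@H]2C(C)C)CO)[C@@H](C(=O)O)[C@H]1C=C | intermediate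
31 | tert-butyl 2-(bromomethyl)prop-2-enoate | C=C(CBr)C(=O)OC(C)(C)C | starting material
32 | metathesis precursor (diene) | CC(C)[C@@H]1CC[C@](O)(COC(=O)/C(=C/[C@@H]2C=C(CO[Si](C)(C)C(C)(C)C)CC[C@H]2C(C)C)CO)[C@@H](C(=O)OCC(=C)C(=O)OC(C)(C)C)[C@H]1C=C | intermediate
33 | protected target (tert-butyl ester, silyl ether) | CC(C)[C@@H]1CC[C@](O)(COC(=O)/C(=C/[C@@H]2C=C(CO[Si](C)(C)C(C)(C)C)CC[C@H]2C(C)C)CO)[C@H]2C(=O)OCC(C(=O)OC(C)(C)C)=C[C@@H]12 | intermediate
34 | CNP0361406.4 | CC(C)[C@@H]1CC[C@](O)(COC(=O)/C(=C/[C@@H]2C=C(CO)CC[C@H]2C(C)C)CO)[C@H]2C(=O)OCC(C(=O)O)=C[C@@H]12 | target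

## Step count and least certain steps

Total: 24 steps. Longest linear sequence: 15 steps (1, 2, 4 to 12, 21 to 24). The alcohol fragment 29 joins after 10 steps (1, 2, 13 to 20).

**Step 12 (key step).** Closure of the strained ring by C–O reductive elimination may be slow. Intermolecular alcoholysis of the acylpalladium (oligoesters) or reduction of the vinylpalladium may then take over, and prolonged heating with base may move the doubly allylic hydrogen of ring C into conjugation.
Fallback, from 16 back to 17: the iodide is methoxycarbonylated intermolecularly (Pd(OAc)2, PPh3, CO, MeOH, Et3N) to the methyl 2-(hydroxymethyl)propenoate F1. LiOH in THF/H2O at 0 °C gives the hydroxy acid F2. The ring is then closed from the carboxyl side with benzenesulfonyl chloride in pyridine at 0 °C (lactonisation of a β-hydroxy acid through its mixed sulfonic anhydride), which returns to 17.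

**Step 13.** The cycloaddition may lose regiocontrol (some head-to-tail adduct) or face control (four-membered ring syn to isopropyl), and the β,γ-unsaturated ketone product may rearrange photochemically by acyl migration on long irradiation.
Fallback, from 4 back to 28: a symmetrical two-carbon partner removes the regiochemical question, and the two carbons are differentiated later. Irradiation of 4 with acetylene gives the cyclobutene ketone F3. Addition of 21 gives the hydroxysilane F4, Tamao oxidation the diol F5, and acetalisation the acetonide F6. Ozonolysis with reductive work-up opens the cyclobutene to the cis dialdehyde F7. One equivalent of methylenetriphenylphosphorane at −78 °C should react at the less hindered formyl group (the one remote from the spiro centre) to give the vinyl aldehyde F8. Chlorite oxidation (NaClO2, NaH2PO4, 2-methylbut-2-ene) then gives 28. This fallback does not cure poor face selectivity.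

**Step 21.** The alkoxide may attack 17 at the allylic CH2–O carbon or at the β-carbon of the alkylidene lactone instead of the acyl carbon, may remove the doubly allylic ring C hydrogen, or may react poorly because the dianion aggregates.
Fallback, from 16 back to 30: the ester bond is made by carbonylative esterification. The hydroxyl of 16 is silylated (Et3SiCl, imidazole) to the triethylsilyl ether F9. Carbonylation of F9 in the presence of 29 (PdCl2(PPh3)2, CO, Et3N, DMF, 50 °C) lets the neutral primary hydroxyl of 29 capture the acylpalladium and gives the coupled silyl ether F10. AcOH/THF/H2O at rt removes the triethylsilyl group selectively and returns to 30.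

**Step 23.** The ruthenium carbene may form slowly at the hindered vinyl group, be held unproductively by the free hydroxyls and ester carbonyls of the large substrate, or give oligomers.
Fallback, from 28 back to 33: ring B is closed before the union on a small substrate without free hydroxyls. Alkylation of 28 with 31 (Cs2CO3, DMF) gives the diene F11. Metathesis under the conditions of step 23, where higher temperature and loading are affordable, gives the bicyclic lactone acetonide F12. AcOH/H2O gives the bicyclic diol F13. NaHMDS (1.0 equiv) is added to a −78 °C mixture of F13 and excess 17 so that the alkoxide is acylated as it forms, which gives 33. This order accepts the risk of ring contraction by the alkoxide that the main route avoids.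

## Further compounds

F1 | step 12 | methyl 2-(hydroxymethyl)-3-(3-{[tert-butyl(dimethyl)silyloxy]methyl}-6-isopropylcyclohex-2-en-1-yl)prop-2-enoate (ester trans to ring C) | COC(=O)/C(=C/[C@@H]1C=C(CO[Si](C)(C)C(C)(C)C)CC[C@H]1C(C)C)CO
F2 | step 12 | 2-(hydroxymethyl)-3-(3-{[tert-butyl(dimethyl)silyloxy]methyl}-6-isopropylcyclohex-2-en-1-yl)prop-2-enoic acid | OC(=O)/C(=C/[C@@H]1C=C(CO[Si](C)(C)C(C)(C)C)CC[C@H]1C(C)C)CO
F3 | step 13 | 5-isopropylbicyclo[4.2.0]oct-7-en-2-one (cis-fused, ring anti to isopropyl) | CC(C)[C@@H]1CCC(=O)[C@H]2C=C[C@@H]12
F4 | step 13 | 5-isopropyl-2-{[isopropoxy(dimethyl)silyl]methyl}bicyclo[4.2.0]oct-7-en-2-ol | CC(C)[C@@H]1CC[C@](O)(C[Si](C)(C)OC(C)C)[C@H]2C=C[C@@H]12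
F5 | step 13 | 2-(hydroxymethyl)-5-isopropylbicyclo[4.2.0]oct-7-en-2-ol | CC(C)[C@@H]1CC[C@](O)(CO)[C@H]2C=C[C@@H]12
F6 | step 13 | spiro acetonide of F5 | CC(C)[C@@H]1CC[C@]5(COC(C)(C)O5)[C@H]2C=C[C@@H]12
F7 | step 13 | 8-isopropyl-2,2-dimethyl-1,3-dioxaspiro[4.5]decane-6,7-dicarbaldehyde (cis) | CC(C)[C@@H]1CC[C@]5(COC(C)(C)O5)[C@@H](C=O)[C@H]1C=O
F8 | step 13 | 7-ethenyl-8-isopropyl-2,2-dimethyl-1,3-dioxaspiro[4.5]decane-6-carbaldehyde | CC(C)[C@@H]1CC[C@]5(COC(C)(C)O5)[C@@H](C=O)[C@H]1C=C
F9 | step 21 | triethylsilyl ether of 16 | I/C(=C/[C@@H]1C=C(CO[Si](C)(C)C(C)(C)C)CC[C@H]1C(C)C)CO[Si](CC)(CC)CC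
F10 | step 21 | triethylsilyl ether of 30 | CC(C)[C@@H]1CC[C@](O)(COC(=O)/C(=C/[C@@H]2C=C(CO[Si](C)(C)C(C)(C)C)CC[C@H]2C(C)C)CO[Si](CC)(CC)CC)[C@@H](C(=O)O)[C@H]1C=C
F11 | step 23 | 2-(tert-butoxycarbonyl)prop-2-en-1-yl ester of 28 | CC(C)[C@@H]1CC[C@]5(COC(C)(C)O5)[C@@H](C(=O)OCC(=C)C(=O)OC(C)(C)C)[C@H]1C=C
F12 | step 23 | bicyclic lactone tert-butyl ester, spiro acetonide | CC(C)[C@@H]1CC[C@]5(COC(C)(C)O5)[C@H]2C(=O)OCC(C(=O)OC(C)(C)C)=C[C@@H]12
F13 | step 23 | bicyclic lactone tert-butyl ester, free diol | CC(C)[C@@H]1CC[C@](O)(CO)[C@H]2C(=O)OCC(C(=O)OC(C)(C)C)=C[C@@H]12
A1 | alternative 1 | 4-isopropyl-3-[(4-methoxybenzyloxy)methyl]-5-nitrocyclohex-1-ene-1-carbaldehyde | O=CC1=C[C@@H](COCc2ccc(OC)cc2)[C@H](C(C)C)[C@@H]([N+](=O)[O-])C1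
A2 | alternative 1 | 3-(4-methoxybenzyloxy)propanal | O=CCCOCc1ccc(OC)cc1
A3 | alternative 1 | (E)-3-methyl-1-nitrobut-1-ene | CC(C)/C=C/[N+](=O)[O-]
A4 | alternative 1 | acrolein | C=CC=O
A5 | alternative 2 | 3-substituted tetronic acid with tethered vinyl group | CC(C)[C@@H](C=C)CC[C@]3(COC(C)(C)O3)C1=C(O)COC1=O
A6 | alternative 2 | bicyclic keto lactone (rings A and B) | CC(C)[C@@H]1CC[C@]3(COC(C)(C)O3)[C@H]2C(=O)OCC(=O)C[C@@H]12
A7 | alternative 3 | acyclic keto acid | CC(C)[C@H](CCC(=O)CO[Si](C)(C)C(C)(C)C)[C@@H](CC(=O)O)C(OC)OC
A8 | alternative 3 | cyclohexane-fused β-lactone | CC(C)[C@@H]1CC[C@@]2(CO[Si](C)(C)C(C)(C)C)OC(=O)[C@H]2[C@H]1C(OC)OC
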